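**Plan**

- Retrosynthesis: the C6–C7 bond of the nine-membered ring is cut first (allyl carbonate plus C6 bis-sulfonyl carbanion). Then come the pyran C4–O bond to the enol carbon, the C5–C1′ bond to the methylene-trione, and the two cyclobutane bonds C1–C11 and C9–C10. This leads back to geraniol, an allenoate and an acylphloroglucinol-derived trione.
- Forward: the cyclobutane is made first by an allenoate–alkene [2+2] on a geraniol-derived diol, and its ester arm is turned into the 2-(carbonatomethyl)allyl unit. The trione is then attached at C5, the pyran is closed, the nine-membered carbocycle is closed, and the two sulfonyl groups are removed.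
- Stereochemistry: C4 comes from Sharpless epoxidation of geraniol and C2-selective hydride opening. C1 comes from the chiral oxazaborolidine of the [2+2]. C9 comes from ligand-controlled copper hydride reduction. C5 comes from enamine catalysis with (R)-diphenylprolinol silyl ether.
- Enabling feature: C8 carries the cyclobutane CH (C9) and, in the product, two CH2 groups (C7 and the exocyclic methylene). A π-allyl centred on C8 therefore has two equivalent CH2 termini, and attack at either one gives the nine-membered ring with the exocyclic methylene.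

Key step: step 19

Remark: locants C1–C11 are those of the caryophyllane skeleton (C1 and C9 cyclobutane CH, C4 the O-bearing quaternary carbon, C5 the ring-fusion CH, C8 the methylene-bearing carbon) and C1′ is the pyran CH2; the enolised trione is drawn as the tautomer of the target SMILES.

**Route**

Step 1
Reactants: 1 phloroglucinol (benzene-1,3,5-triol)
Product: 2 2-methyl-1-(2,4,6-trihydroxyphenyl)propan-1-one
Conditions: isobutyryl chloride, AlCl3, PhNO2/CH2Cl2, 0 °C to rt; aq. HCl
Reagents that add atoms: isobutyryl chloride, CC(C)C(Cl)=O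
Why: Friedel–Crafts C-acylation of the very electron-rich arene stops after one acyl group because the new ketone deactivates the ring.

Step 2
Reactants: 2 2-methyl-1-(2,4,6-trihydroxyphenyl)propan-1-one
Product: 3 3,5-dihydroxy-6,6-dimethyl-2-(2-methylpropanoyl)cyclohexa-2,4-dien-1-one (enol form of 2-isobutyryl-4,4-dimethylcyclohexane-1,3,5-trione)
Conditions: NaOMe (3 equiv), MeI (2.2 equiv), MeOH, 0 °C to rt
Reagents that add atoms: iodomethane, CI
Why: Dearomatising double C-methylation of the acylphloroglucinol phenoxide, in which the second methyl group enters the carbon already methylated and gives the gem-dimethyl trione with one free ring CH.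

Step 3
Reactants: 3 3,5-dihydroxy-6,6-dimethyl-2-(2-methylpropanoyl)cyclohexa-2,4-dien-1-one
Product: 4 3,5-dihydroxy-6,6-dimethyl-2-(2-methylpropanoyl)-4-[(phenylsulfonyl)methyl]cyclohexa-2,4-dien-1-one
Conditions: 37% aq. CH2O, PhSO2Na, HCO2H/H2O, rt
Reagents that add atoms: formaldehyde, C=O; sodium benzenesulfinate, [Na+].[O-]S(=O)c1ccccc1
Why: Mannich-type three-component sulfonylmethylation, in which Knoevenagel condensation at the free ring CH gives the methylene-trione and sulfinate traps it, yielding a storable precursor that releases the quinone methide with mild base.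

Step 4
Reactants: 5 buta-2,3-dienoic acid
Product: 6 2,2,2-trifluoroethyl buta-2,3-dienoate
Conditions: CF3CH2OH, DCC, CH2Cl2, 0 °C
Reagents that add atoms: 2,2,2-trifluoroethanol, OCC(F)(F)F
Why: Steglich-type carbodiimide esterification gives the electron-poor allenoate that is the reactive partner for Lewis acid-catalysed [2+2] cycloaddition.

Step 5
Reactants: 7 geraniol, (2E)-3,7-dimethylocta-2,6-dien-1-ol
Product: 8 (2S,3S)-2,3-epoxygeraniol, [(2S,3S)-3-methyl-3-(4-methylpent-3-en-1-yl)oxiran-2-yl]methanol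
Conditions: Ti(OiPr)4 (5 mol%), L-(+)-diethyl tartrate (7.5 mol%), t-BuOOH, 4 Å MS, CH2Cl2, −20 °C
Reagents that add atoms: tert-butyl hydroperoxide, CC(C)(C)OO
Why: Sharpless asymmetric epoxidation, in which the titanium–L-(+)-tartrate complex delivers oxygen to one face of the (E)-allylic alcohol only and so sets the future C4 (3S in 8), while the remote non-allylic alkene is not touched.

Step 6
Reactants: 8 (2S,3S)-2,3-epoxygeraniol
Product: 9 (3S)-3,7-dimethyloct-6-ene-1,3-diol
Conditions: NaAlH2(OCH2CH2OMe)2, THF, 0 °C to rt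
Reagents that add atoms: none
Why: Regioselective reductive opening of a 2,3-epoxy alcohol, in which hydride is delivered from the aluminium alkoxide at O1 to C2, so the C–O bond at the quaternary carbon and its configuration are kept.

Step 7
Reactants: 9 (3S)-3,7-dimethyloct-6-ene-1,3-diol
Product: 10 (3S)-3,7-dimethyl-1,3-bis(triethylsilyloxy)oct-6-ene
Conditions: Et3SiOTf (2.5 equiv), 2,6-lutidine, CH2Cl2, −78 to 0 °C
Reagents that add atoms: triethylsilyl trifluoromethanesulfonate, CC[Si](CC)(CC)OS(=O)(=O)C(F)(F)F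
Why: Silylation with the silyl triflate protects both the primary and the hindered tertiary hydroxyl in one operation and leaves only the trisubstituted alkene as a reactive site.

Step 8
Reactants: 10 (3S)-3,7-dimethyl-1,3-bis(triethylsilyloxy)oct-6-ene; 6 2,2,2-trifluoroethyl buta-2,3-dienoate
Product: 11 2,2,2-trifluoroethyl (2E)-2-{(2S)-3,3-dimethyl-2-[(3S)-3-methyl-3,5-bis(triethylsilyloxy)pentyl]cyclobutylidene}acetate
Conditions: (S)-B-(o-tolyl)oxazaborolidine derived from α,α-diphenylprolinol (30 mol%), AlBr3 (25 mol%), CH2Cl2, −78 to −40 °C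
Reagents that add atoms: none
Why: Lewis acid-catalysed allenoate–alkene [2+2] cycloaddition, in which the CH end of the trisubstituted alkene bonds to the central allene carbon and the CMe2 end to the allene CH2, giving the gem-dimethylcyclobutane, while the chiral oxazaborolidinium shields one face so that C1 is set by the catalyst (its antipode is used if the sense proves opposite).

Step 9
Reactants: 11 2,2,2-trifluoroethyl (2E)-2-{(2S)-3,3-dimethyl-2-[(3S)-3-methyl-3,5-bis(triethylsilyloxy)pentyl]cyclobutylidene}acetate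
Product: 12 2,2,2-trifluoroethyl 2-{(1R,2R)-3,3-dimethyl-2-[(3S)-3-methyl-3,5-bis(triethylsilyloxy)pentyl]cyclobutyl}acetate (trans-cyclobutane)
Conditions: Cu(OAc)2·H2O (5 mol%), (R)-DTBM-SEGPHOS (5.5 mol%), (EtO)2MeSiH, t-BuOH, toluene, 0 °C to rt
Reagents that add atoms: none
Why: Copper hydride conjugate reduction of a geometrically defined β,β-disubstituted enoate, in which the chiral bisphosphine, not the substrate, decides the face of C9 that receives hydride, and the ligand antipode is chosen so that H enters cis to the C1 side chain and gives the trans-cyclobutane.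

Step 10
Reactants: 12 2,2,2-trifluoroethyl 2-{(1R,2R)-3,3-dimethyl-2-[(3S)-3-methyl-3,5-bis(triethylsilyloxy)pentyl]cyclobutyl}acetate
Product: 13 2-{(1R,2R)-3,3-dimethyl-2-[(3S)-3-methyl-3,5-bis(triethylsilyloxy)pentyl]cyclobutyl}acetaldehyde
Conditions: i-Bu2AlH (1.1 equiv), CH2Cl2, −78 °C; aq. potassium sodium tartrate
Reagents that add atoms: none
Why: Partial reduction of the activated trifluoroethyl ester stops at the aluminium hemiacetal at low temperature and gives the aldehyde on work-up.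

Step 11
Reactants: 13 2-{(1R,2R)-3,3-dimethyl-2-[(3S)-3-methyl-3,5-bis(triethylsilyloxy)pentyl]cyclobutyl}acetaldehyde
Product: 14 2-{(1S,2R)-3,3-dimethyl-2-[(3S)-3-methyl-3,5-bis(triethylsilyloxy)pentyl]cyclobutyl}prop-2-enal
Conditions: 37% aq. CH2O, pyrrolidine (10 mol%), propionic acid (10 mol%), i-PrOH, 45 °C
Reagents that add atoms: formaldehyde, C=O
Why: Amine-catalysed α-methylenation (Mannich condensation then elimination) turns the CH2 next to the aldehyde into the future C8 methylene, and C9 is not enolisable so its configuration is kept.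

Step 12
Reactants: 14 2-{(1S,2R)-3,3-dimethyl-2-[(3S)-3-methyl-3,5-bis(triethylsilyloxy)pentyl]cyclobutyl}prop-2-enal
Product: 15 2-{(1S,2R)-3,3-dimethyl-2-[(3S)-3-methyl-3,5-bis(triethylsilyloxy)pentyl]cyclobutyl}prop-2-en-1-ol
Conditions: NaBH4, CeCl3·7H2O, MeOH, −40 °C
Reagents that add atoms: none
Why: Luche reduction gives clean 1,2-reduction of the 2-substituted acrolein to the 2-substituted allylic alcohol.

Step 13
Reactants: 15 2-{(1S,2R)-3,3-dimethyl-2-[(3S)-3-methyl-3,5-bis(triethylsilyloxy)pentyl]cyclobutyl}prop-2-en-1-ol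
Product: 16 methyl 2-{(1S,2R)-3,3-dimethyl-2-[(3S)-3-methyl-3,5-bis(triethylsilyloxy)pentyl]cyclobutyl}prop-2-en-1-yl carbonate
Conditions: ClCO2Me, pyridine, CH2Cl2, 0 °C
Reagents that add atoms: methyl chloroformate, COC(Cl)=O
Why: O-acylation of the primary allylic alcohol installs the leaving group for the later π-allyl formation and masks the alcohol during the following oxidation.

Step 14
Reactants: 16 methyl 2-{(1S,2R)-3,3-dimethyl-2-[(3S)-3-methyl-3,5-bis(triethylsilyloxy)pentyl]cyclobutyl}prop-2-en-1-yl carbonate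
Product: 17 methyl 2-{(1S,2R)-3,3-dimethyl-2-[(3S)-3-methyl-5-oxo-3-(triethylsilyloxy)pentyl]cyclobutyl}prop-2-en-1-yl carbonate
Conditions: (COCl)2, DMSO, CH2Cl2, −78 to −40 °C; Et3N, −78 °C to rt
Reagents that add atoms: none
Why: Swern conditions convert a primary triethylsilyl ether directly into the aldehyde while the hindered tertiary silyl ether is inert, so the C6 aldehyde is unveiled without a separate deprotection.

Step 15
Reactants: 17 methyl 2-{(1S,2R)-3,3-dimethyl-2-[(3S)-3-methyl-5-oxo-3-(triethylsilyloxy)pentyl]cyclobutyl}prop-2-en-1-yl carbonate; 4 3,5-dihydroxy-6,6-dimethyl-2-(2-methylpropanoyl)-4-[(phenylsulfonyl)methyl]cyclohexa-2,4-dien-1-one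
Product: 20 methyl 2-{(1S,2R)-2-[(3S)-3-{(3R)-2,5-dihydroxy-8,8-dimethyl-6-(2-methylpropanoyl)-7-oxo-3,4,7,8-tetrahydro-2H-chromen-3-yl}-3-(triethylsilyloxy)butyl]-3,3-dimethylcyclobutyl}prop-2-en-1-yl carbonate (lactol, both anomers), via quinone methide 18 (not isolated), via open-chain aldehyde 19 (not isolated)
Conditions: (R)-α,α-diphenylprolinol trimethylsilyl ether (20 mol%), NaHCO3, CH2Cl2/H2O, 0 °C to rt
Reagents that add atoms: none
Why: Enamine-catalysed Michael addition of an aldehyde to an ortho-quinone methide released from its sulfone by base, in which the diphenyl(silyloxy)methyl group blocks one face of the E-enamine so that the C5–C1′ bond forms with 5R configuration under catalyst control, and hemiacetal closure onto the trione enol protects the new α-stereocentre from epimerisation.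

Step 16
Reactants: 20 lactol (named in step 15)
Product: 21 methyl 2-{(1S,2R)-2-[(3S,4R)-4-{[2,6-dihydroxy-3,3-dimethyl-5-(2-methylpropanoyl)-4-oxocyclohexa-1,5-dien-1-yl]methyl}-3-methyl-5,5-bis(phenylthio)-3-(triethylsilyloxy)pentyl]-3,3-dimethylcyclobutyl}prop-2-en-1-yl carbonate
Conditions: PhSSiMe3 (2.5 equiv), ZnI2 (10 mol%), CH2Cl2, 0 °C to rt
Reagents that add atoms: (phenylthio)trimethylsilane, C[Si](C)(C)Sc1ccccc1
Why: Lewis acid-mediated thioacetalisation opens the lactol at C6 (the trione enol oxygen is a good leaving group) and fixes C6 as the diphenyl dithioacetal under conditions that spare the silyl ether, the carbonate and the C5 stereocentre.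

Step 17
Reactants: 21 dithioacetal (named in step 16)
Product: 23 methyl 2-{(1S,2R)-2-[2-{(2S,3R)-3-[bis(phenylthio)methyl]-5-hydroxy-2,8,8-trimethyl-6-(2-methylpropanoyl)-7-oxo-3,4,7,8-tetrahydro-2H-chromen-2-yl}ethyl]-3,3-dimethylcyclobutyl}prop-2-en-1-yl carbonate, via tertiary alcohol 22 (not isolated)
Conditions: HF·pyridine, pyridine, THF, 0 °C to rt; then pyridinium p-toluenesulfonate (cat.), 4 Å MS, CH2Cl2, rt
Reagents that add atoms: none
Why: After desilylation the C4 hydroxyl adds to the one ring ketone that is not part of the acyl-enol chelate (the one next to the gem-dimethyl carbon), and the hemiketal dehydrates to the vinylogous ester (cyclodehydration of a δ-hydroxy-1,3-dione), so the C4–O bond is never broken and C4 keeps its configuration.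

Step 18
Reactants: 23 pyran dithioacetal (named in step 17)
Product: 24 methyl 2-{(1S,2R)-2-[2-{(2S,3R)-3-[bis(phenylsulfonyl)methyl]-5-hydroxy-2,8,8-trimethyl-6-(2-methylpropanoyl)-7-oxo-3,4,7,8-tetrahydro-2H-chromen-2-yl}ethyl]-3,3-dimethylcyclobutyl}prop-2-en-1-yl carbonate
Conditions: (NH4)6Mo7O24·4H2O (20 mol%), 30% H2O2, EtOH/THF, 0 °C to rt
Reagents that add atoms: hydrogen peroxide, OO
Why: Molybdate-catalysed peroxide oxidation takes both sulfides to sulfones and is selective for sulfur over the 1,1-disubstituted alkene and the electron-poor enol ether.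

Step 19
Reactants: 24 bis-sulfone allyl carbonate (named in step 18)
Product: 26 (1R,4S,5R,9S)-6,6-bis(phenylsulfonyl) derivative of the target (nine-membered ring closed, exocyclic methylene at C8), via disodium salt 25 (not isolated)
Conditions: NaH (2.2 equiv), THF, 0 °C; slow addition to Pd(PPh3)4 (10 mol%), Ph2PCH2CH2PPh2 (10 mol%), THF, 65 °C, final 0.003 M; aq. HCl
Reagents that add atoms: none
Why: Zerovalent palladium ionises the allylic carbonate to a 2-substituted π-allyl complex centred on C8, and the sodium bis(phenylsulfonyl)methanide at C6 attacks one CH2 terminus on the face opposite to palladium, forming C6–C7. The closest known reaction type is the palladium-catalysed intramolecular allylic alkylation of bis-sulfonyl carbanions used for medium and large carbocycles. The nine-membered ring closes with the attacked terminus and the central allyl carbon inside the ring, so the other terminus becomes the exocyclic methylene, and because both termini are equivalent there is no regiochemical issue. No stereocentre is formed and C1, C4, C5 and C9 are not touched. The step needs C-alkylation at the bis-sulfonyl carbon in preference to the trione enolate and ring closure in preference to oligomerisation; the first is secured by the much higher nucleophilicity of the softer carbanion and the reversibility of any O-allylation, the second by slow addition at high dilution.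

Step 20
Reactants: 26 cyclised bis-sulfone (named in step 19)
Product: 27 CNP0497637.1, the target, (1R,4S,5R,9S)
Conditions: Mg turnings, MeOH, rt to 50 °C; aq. NH4Cl
Reagents that add atoms: none
Why: Dissolving-metal reductive desulfonylation cleaves both C–S bonds of the geminal bis-sulfone by electron transfer and protonation, leaves the enolate-protected trione and the isolated alkene alone, and touches no stereocentre.

**Compound list**

1 | phloroglucinol | Oc1cc(O)cc(O)c1 | starting material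
2 | 2-methyl-1-(2,4,6-trihydroxyphenyl)propan-1-one | CC(C)C(=O)c1c(O)cc(O)cc1O | intermediate
3 | 3,5-dihydroxy-6,6-dimethyl-2-(2-methylpropanoyl)cyclohexa-2,4-dien-1-one | CC(C)C(=O)C1=C(O)C=C(O)C(C)(C)C1=O | intermediate
4 | 3,5-dihydroxy-6,6-dimethyl-2-(2-methylpropanoyl)-4-[(phenylsulfonyl)methyl]cyclohexa-2,4-dien-1-one | CC(C)C(=O)C1=C(O)C(CS(=O)(=O)c2ccccc2)=C(O)C(C)(C)C1=O | intermediate
5 | buta-2,3-dienoic acid | C=C=CC(=O)O | starting material
6 | 2,2,2-trifluoroethyl buta-2,3-dienoate | C=C=CC(=O)OCC(F)(F)F | intermediate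
7 | geraniol | CC(C)=CCC/C(C)=C/CO | starting material
8 | (2S,3S)-2,3-epoxygeraniol | CC(C)=CCC[C@]1(C)O[C@H]1CO | intermediate
9 | (3S)-3,7-dimethyloct-6-ene-1,3-diol | CC(C)=CCC[C@@](C)(CCO)O | intermediate
10 | (3S)-3,7-dimethyl-1,3-bis(triethylsilyloxy)oct-6-ene | CC(C)=CCC[C@@](C)(CCO[Si](CC)(CC)CC)O[Si](CC)(CC)CC | intermediate
11 | 2,2,2-trifluoroethyl (2E)-2-{(2S)-3,3-dimethyl-2-[(3S)-3-methyl-3,5-bis(triethylsilyloxy)pentyl]cyclobutylidene}acetate | FC(F)(F)COC(=O)/C=C1\CC(C)(C)[C@@H]1CC[C@@](C)(CCO[Si](CC)(CC)CC)O[Si](CC)(CC)CC | intermediate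
12 | 2,2,2-trifluoroethyl 2-{(1R,2R)-3,3-dimethyl-2-[(3S)-3-methyl-3,5-bis(triethylsilyloxy)pentyl]cyclobutyl}acetate | FC(F)(F)COC(=O)C[C@H]1CC(C)(C)[C@@H]1CC[C@@](C)(CCO[Si](CC)(CC)CC)O[Si](CC)(CC)CC | intermediate
13 | 2-{(1R,2R)-3,3-dimethyl-2-[(3S)-3-methyl-3,5-bis(triethylsilyloxy)pentyl]cyclobutyl}acetaldehyde | O=CC[C@H]1CC(C)(C)[C@@H]1CC[C@@](C)(CCO[Si](CC)(CC)CC)O[Si](CC)(CC)CC | intermediate
14 | 2-{(1S,2R)-3,3-dimethyl-2-[(3S)-3-methyl-3,5-bis(triethylsilyloxy)pentyl]cyclobutyl}prop-2-enal | O=CC(=C)[C@H]1CC(C)(C)[C@@H]1CC[C@@](C)(CCO[Si](CC)(CC)CC)O[Si](CC)(CC)CC | intermediate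
15 | 2-{(1S,2R)-3,3-dimethyl-2-[(3S)-3-methyl-3,5-bis(triethylsilyloxy)pentyl]cyclobutyl}prop-2-en-1-ol | OCC(=C)[C@H]1CC(C)(C)[C@@H]1CC[C@@](C)(CCO[Si](CC)(CC)CC)O[Si](CC)(CC)CC | intermediate
16 | methyl 2-{(1S,2R)-3,3-dimethyl-2-[(3S)-3-methyl-3,5-bis(triethylsilyloxy)pentyl]cyclobutyl}prop-2-en-1-yl carbonate | COC(=O)OCC(=C)[C@H]1CC(C)(C)[C@@H]1CC[C@@](C)(CCO[Si](CC)(CC)CC)O[Si](CC)(CC)CC | intermediate
17 | methyl 2-{(1S,2R)-3,3-dimethyl-2-[(3S)-3-methyl-5-oxo-3-(triethylsilyloxy)pentyl]cyclobutyl}prop-2-en-1-yl carbonate | COC(=O)OCC(=C)[C@H]1CC(C)(C)[C@@H]1CC[C@@](C)(CC=O)O[Si](CC)(CC)CC | intermediate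
18 | 5-hydroxy-2,2-dimethyl-6-methylidene-4-(2-methylpropanoyl)cyclohex-4-ene-1,3-dione (quinone methide) | C=C1C(=O)C(C)(C)C(=O)C(C(=O)C(C)C)=C1O | intermediate
19 | methyl 2-{(1S,2R)-2-[(3S,4R)-4-{[2,6-dihydroxy-3,3-dimethyl-5-(2-methylpropanoyl)-4-oxocyclohexa-1,5-dien-1-yl]methyl}-3-methyl-5-oxo-3-(triethylsilyloxy)pentyl]-3,3-dimethylcyclobutyl}prop-2-en-1-yl carbonate (open-chain aldehyde) | COC(=O)OCC(=C)[C@H]1CC(C)(C)[C@@H]1CC[C@](C)(O[Si](CC)(CC)CC)[C@H](C=O)CC1=C(O)C(C)(C)C(=O)C(C(=O)C(C)C)=C1O | intermediate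
20 | methyl 2-{(1S,2R)-2-[(3S)-3-{(3R)-2,5-dihydroxy-8,8-dimethyl-6-(2-methylpropanoyl)-7-oxo-3,4,7,8-tetrahydro-2H-chromen-3-yl}-3-(triethylsilyloxy)butyl]-3,3-dimethylcyclobutyl}prop-2-en-1-yl carbonate (lactol, both anomers) | COC(=O)OCC(=C)[C@H]1CC(C)(C)[C@@H]1CC[C@](C)(O[Si](CC)(CC)CC)[C@H]1CC2=C(OC1O)C(C)(C)C(=O)C(C(=O)C(C)C)=C2O | intermediate
21 | methyl 2-{(1S,2R)-2-[(3S,4R)-4-{[2,6-dihydroxy-3,3-dimethyl-5-(2-methylpropanoyl)-4-oxocyclohexa-1,5-dien-1-yl]methyl}-3-methyl-5,5-bis(phenylthio)-3-(triethylsilyloxy)pentyl]-3,3-dimethylcyclobutyl}prop-2-en-1-yl carbonate | COC(=O)OCC(=C)[C@H]1CC(C)(C)[C@@H]1CC[C@](C)(O[Si](CC)(CC)CC)[C@H](C(Sc1ccccc1)Sc1ccccc1)CC1=C(O)C(C)(C)C(=O)C(C(=O)C(C)C)=C1O | intermediate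
22 | methyl 2-{(1S,2R)-2-[(3S,4R)-4-{[2,6-dihydroxy-3,3-dimethyl-5-(2-methylpropanoyl)-4-oxocyclohexa-1,5-dien-1-yl]methyl}-3-hydroxy-3-methyl-5,5-bis(phenylthio)pentyl]-3,3-dimethylcyclobutyl}prop-2-en-1-yl carbonate (tertiary alcohol) | COC(=O)OCC(=C)[C@H]1CC(C)(C)[C@@H]1CC[C@](C)(O)[C@H](C(Sc1ccccc1)Sc1ccccc1)CC1=C(O)C(C)(C)C(=O)C(C(=O)C(C)C)=C1O | intermediate
23 | methyl 2-{(1S,2R)-2-[2-{(2S,3R)-3-[bis(phenylthio)methyl]-5-hydroxy-2,8,8-trimethyl-6-(2-methylpropanoyl)-7-oxo-3,4,7,8-tetrahydro-2H-chromen-2-yl}ethyl]-3,3-dimethylcyclobutyl}prop-2-en-1-yl carbonate | COC(=O)OCC(=C)[C@H]1CC(C)(C)[C@@H]1CC[C@]1(C)OC2=C(C[C@H]1C(Sc1ccccc1)Sc1ccccc1)C(O)=C(C(=O)C(C)C)C(=O)C2(C)C | intermediate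
24 | methyl 2-{(1S,2R)-2-[2-{(2S,3R)-3-[bis(phenylsulfonyl)methyl]-5-hydroxy-2,8,8-trimethyl-6-(2-methylpropanoyl)-7-oxo-3,4,7,8-tetrahydro-2H-chromen-2-yl}ethyl]-3,3-dimethylcyclobutyl}prop-2-en-1-yl carbonate | COC(=O)OCC(=C)[C@H]1CC(C)(C)[C@@H]1CC[C@]1(C)OC2=C(C[C@H]1C(S(=O)(=O)c1ccccc1)S(=O)(=O)c1ccccc1)C(O)=C(C(=O)C(C)C)C(=O)C2(C)C | intermediate
25 | disodium salt of 24 (trione enolate and C6 bis-sulfonyl carbanion) | [Na+].[Na+].COC(=O)OCC(=C)[C@H]1CC(C)(C)[C@@H]1CC[C@]1(C)OC2=C(C[C@H]1[C-](S(=O)(=O)c1ccccc1)S(=O)(=O)c1ccccc1)C([O-])=C(C(=O)C(C)C)C(=O)C2(C)C | intermediate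
26 | (1R,4S,5R,9S)-6,6-bis(phenylsulfonyl) derivative of the target | C=C1CC(S(=O)(=O)c2ccccc2)(S(=O)(=O)c2ccccc2)[C@@H]2CC3=C(O[C@@]2(C)CC[C@@H]2[C@@H]1CC2(C)C)C(C)(C)C(=O)C(C(=O)C(C)C)=C3O | intermediate
27 | CNP0497637.1, (1R,4S,5R,9S) | C=C1CC[C@@H]2CC3=C(O[C@@]2(C)CC[C@@H]2[C@@H]1CC2(C)C)C(C)(C)C(=O)C(C(=O)C(C)C)=C3O | target

**Step count**

Total: 20 steps. Longest linear sequence: 16 steps (geraniol 7 to target 27, steps 5–20).

**Steps most likely to fail**

1. Step 19. The ring closure may lose to intermolecular alkylation, or the tertiary bis-sulfonyl carbanion next to the C5 branch may be too hindered to reach the allyl terminus. The fallback reverses the polarity of the same C6–C7 bond; it sets out from 23 and returns at 27. Pd(dba)2-catalysed silylation of the allylic carbonate with Me3SiSiMe3 should give the 2-substituted allylsilane F1. Me2S+SMe BF4− then ionises one C–S bond of the dithioacetal, and the C6 thionium ion is captured by the allylsilane terminus, which closes the nine-membered ring and regenerates the exocyclic methylene in the cyclic sulfide F2. Oxidation with (NH4)6Mo7O24·4H2O/H2O2 gives the monosulfone F3, and Mg in MeOH removes the sulfonyl group to give 27.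

2. Step 15. The enamine may lose the β-silyloxy group to give an enal, or the hindered α-carbon may react with poor facial selectivity. The fallback replaces catalyst control by a covalently bound auxiliary; it sets out from 17 and returns at 20. Condensation with (S)-1-amino-2-(methoxymethyl)pyrrolidine gives the SAMP hydrazone F4. Deprotonation with LiN(i-Pr)2 at −78 °C (faster at the hydrazone than attack on the carbonate) and addition of the lithium salt of 4, which releases 18, should give the Michael adduct F5 with the same C5 configuration. Aqueous oxalic acid cleaves the hydrazone to 19, which closes to 20.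

3. Step 9. Hydride may add to the less hindered C9 face against the ligand preference and give the cis-cyclobutane. The fallback sets C9 under thermodynamic control; it sets out from 11 and returns at 15. i-Bu2AlH reduces the ester to the allylic alcohol F6. Hydroboration with BH3·THF and NaOH/H2O2 gives the 1,2-diol F7 as a mixture at C9. NaOCl in AcOH oxidises the secondary alcohol only, and 1,8-diazabicyclo[5.4.0]undec-7-ene equilibrates the α-stereocentre to the trans hydroxy ketone F8. Wittig methylenation with excess Ph3P=CH2 gives 15.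

Further compounds
F1 | step 19 | allylsilane: 23 with CH2SiMe3 in place of CH2OCO2Me | C[Si](C)(C)CC(=C)[C@H]1CC(C)(C)[C@@H]1CC[C@]1(C)OC2=C(C[C@H]1C(Sc1ccccc1)Sc1ccccc1)C(O)=C(C(=O)C(C)C)C(=O)C2(C)C
F2 | step 19 | cyclic sulfide: 6-(phenylthio) derivative of the target (C6 epimers) | C=C1CC(Sc2ccccc2)[C@@H]2CC3=C(O[C@@]2(C)CC[C@@H]2[C@@H]1CC2(C)C)C(C)(C)C(=O)C(C(=O)C(C)C)=C3O
F3 | step 19 | monosulfone: 6-(phenylsulfonyl) derivative of the target (C6 epimers) | C=C1CC(S(=O)(=O)c2ccccc2)[C@@H]2CC3=C(O[C@@]2(C)CC[C@@H]2[C@@H]1CC2(C)C)C(C)(C)C(=O)C(C(=O)C(C)C)=C3O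
F4 | step 15 | SAMP hydrazone of aldehyde 17 | COC(=O)OCC(=C)[C@H]1CC(C)(C)[C@@H]1CC[C@@](C)(C/C=N/N1CCC[C@H]1COC)O[Si](CC)(CC)CC
F5 | step 15 | SAMP hydrazone (5S) of open-chain aldehyde 19 | COC(=O)OCC(=C)[C@H]1CC(C)(C)[C@@H]1CC[C@](C)(O[Si](CC)(CC)CC)[C@H](/C=N/N1CCC[C@H]1COC)CC1=C(O)C(C)(C)C(=O)C(C(=O)C(C)C)=C1O
F6 | step 9 | (2E)-2-{(2S)-3,3-dimethyl-2-[(3S)-3-methyl-3,5-bis(triethylsilyloxy)pentyl]cyclobutylidene}ethanol | OC/C=C1\CC(C)(C)[C@@H]1CC[C@@](C)(CCO[Si](CC)(CC)CC)O[Si](CC)(CC)CC
F7 | step 9 | 1-{(2R)-3,3-dimethyl-2-[(3S)-3-methyl-3,5-bis(triethylsilyloxy)pentyl]cyclobutyl}ethane-1,2-diol (mixture at C9 and the carbinol carbon) | OCC(O)C1CC(C)(C)[C@@H]1CC[C@@](C)(CCO[Si](CC)(CC)CC)O[Si](CC)(CC)CC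
F8 | step 9 | 1-{(1S,2R)-3,3-dimethyl-2-[(3S)-3-methyl-3,5-bis(triethylsilyloxy)pentyl]cyclobutyl}-2-hydroxyethanone (trans) | OCC(=O)[C@H]1CC(C)(C)[C@@H]1CC[C@@](C)(CCO[Si](CC)(CC)CC)O[Si](CC)(CC)CC
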